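**Plan**

- Locants: ring B is C1(CH3)–C2(OAc)–C3H2–C4(side chain)–C4a–C8a. Ring A is C4a–C5–C6(CH2OAc)–C7–C8(OH)–C8a. The side-chain stereocentre is C11.
- Retrosynthetic cuts, in order: the acetates and the O-protecting groups; C2–H (ketone reduction); C1–CH3 (enamine methylation); C2–C3 (closure of ring B by alkene hydroacylation); C4a–C4 (branch-selective Heck reaction with (S)-β-citronellene); C8a–C1 (ortho-lithiation, oxirane).
- Enabling feature: C2 and C3 are the only non-benzylic atoms of ring B. Cutting between them leaves two ortho arms on the C4a–C8a edge of ring A: a C1H2–C2HO arm and a C4(=C3H2) α-alkylstyrene arm. The formyl C–H and the alkene terminus are six atoms apart, and the C8 ether oxygen sits where it can chelate an acyl metal at C2.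
- Forward: ring A is bought; the C8a arm and then the C4a arm are attached; ring B is closed at C2–C3 at the ketone level; C1 is methylated; C2 is reduced; the acetates come last.
- Stereochemistry: C11 from (S)-β-citronellene; C4 from the chiral rhodium catalyst in the ring closure; C1 by thermodynamic 1,4-trans equilibration of the 2-tetralone; C2 by oxazaborolidine-controlled reduction.

Key step: step 5

Assumption: in step 5 whichever antipode of DTBM-SEGPHOS delivers (4S) is meant, with the sense to be confirmed on the first run. The (R)-oxazaborolidine in step 7 is written as the antipode that delivers (2S); its sense also has to be confirmed on the first run and the antipode taken if needed. Names of the bicyclic compounds use the locants of the plan.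

**Step 1**
Reactants: 1 (3-chloro-5-methoxyphenyl)methanol
Product: 2 tert-butyl[(3-chloro-5-methoxyphenyl)methoxy]dimethylsilane
Conditions: TBSCl, imidazole, DMF, rt
Reagents that add atoms: tert-butyldimethylsilyl chloride, CC(C)(C)[Si](C)(C)Cl
Why: Silylation of the benzylic alcohol gives an ether that tolerates organolithium, Lewis acid and silyl triflate and that does not act as a directing group.

**Step 2**
Reactants: 2 tert-butyl[(3-chloro-5-methoxyphenyl)methoxy]dimethylsilane, 3 oxirane
Product: 5 2-[4-({[tert-butyl(dimethyl)silyl]oxy}methyl)-2-chloro-6-methoxyphenyl]ethan-1-ol, via aryllithium 4 (not isolated)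
Conditions: n-BuLi, THF, −78 °C; then oxirane, BF3·OEt2, −78 °C
Reagents that add atoms: none
Why: Directed ortho-metalation, in which n-BuLi removes the ring proton flanked by the methoxy director and the acidifying chlorine (no chlorine–lithium exchange at −78 °C), and the aryllithium opens BF3-activated oxirane before it can lose LiCl to an aryne.

**Step 3**
Reactants: 5 2-[4-({[tert-butyl(dimethyl)silyl]oxy}methyl)-2-chloro-6-methoxyphenyl]ethan-1-ol, 6 (S)-β-citronellene [(3S)-3,7-dimethylocta-1,6-diene]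
Product: 7 tert-butyl({3-[(3S)-3,7-dimethylocta-1,6-dien-2-yl]-5-methoxy-4-{2-[(triethylsilyl)oxy]ethyl}phenyl}methoxy)dimethylsilane
Conditions: Ni(cod)2 (10 mol %), 1,4-bis(dicyclohexylphosphino)butane (12 mol %), Et3SiOTf (2.5 equiv), Et3N, toluene, 60 °C
Reagents that add atoms: triethylsilyl trifluoromethanesulfonate, CC[Si](CC)(CC)OS(=O)(=O)C(F)(F)F
Why: Branch-selective cationic Mizoroki–Heck reaction of an aryl chloride with an unbiased terminal olefin under zerovalent nickel/bisphosphine catalysis, with Et3SiOTf as chloride abstractor, should put the aryl group on the internal carbon and give the 1,1-disubstituted styrene, the free alcohol being silylated in the flask; the trisubstituted alkene does not insert and the amine base suppresses chain-walking toward C11.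

**Step 4**
Reactants: 7 tert-butyl({3-[(3S)-3,7-dimethylocta-1,6-dien-2-yl]-5-methoxy-4-{2-[(triethylsilyl)oxy]ethyl}phenyl}methoxy)dimethylsilane
Product: 8 2-[4-({[tert-butyl(dimethyl)silyl]oxy}methyl)-2-[(3S)-3,7-dimethylocta-1,6-dien-2-yl]-6-methoxyphenyl]acetaldehyde
Conditions: (COCl)2, DMSO, CH2Cl2, −78 to −40 °C; then Et3N, −78 to 0 °C
Reagents that add atoms: none
Why: Swern oxidation converts a primary triethylsilyl ether directly into the aldehyde (the chlorosulfonium ion attacks the silyl ether oxygen and Et3SiCl is lost), while the primary TBS ether, the aryl ether and both alkenes are left; the arylacetaldehyde is taken on crude.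

**Step 5**
Reactants: 8 2-[4-({[tert-butyl(dimethyl)silyl]oxy}methyl)-2-[(3S)-3,7-dimethylocta-1,6-dien-2-yl]-6-methoxyphenyl]acetaldehyde
Product: 9 (4S)-6-({[tert-butyl(dimethyl)silyl]oxy}methyl)-8-methoxy-4-[(2S)-6-methylhept-5-en-2-yl]-3,4-dihydronaphthalen-2(1H)-one
Conditions: [Rh(cod)Cl]2 (2.5 mol %), DTBM-SEGPHOS (5.5 mol %; enantiomer chosen for the 4S configuration of 9), Na[B(3,5-(CF3)2C6H3)4] (6 mol %), 1,4-dioxane, 60 °C
Reagents that add atoms: none
Why: Proposed new method: oxidative addition of the cationic monovalent rhodium bisphosphine into the formyl C–H of 8 gives an acyl rhodium hydride (trivalent rhodium) that the C8 methoxy oxygen can hold in a six-membered chelate against decarbonylation; the tethered C3=C4 alkene then inserts into Rh–H with hydride going to C4 and rhodium to the terminal C3, and C2–C3 reductive elimination from the seven-membered acyl alkyl rhodacycle releases the ketone. The closest known reactions are the rhodium/bisphosphine hydroacylation of 2-(1-substituted vinyl)benzaldehydes to 3-substituted indanones and of ortho-allylbenzaldehydes to tetralones; new here is the aliphatic arylacetaldehyde donor combined with six-ring closure onto an α-branched styrene. Ring B closes in the 6-endo-trig mode (the acyl carbon C2 bonds to the alkene terminus C3 and both alkene carbons end up in the ring). The only new stereocentre, C4, is fixed in the hydride insertion, where the chiral bisphosphine selects the alkene face (catalyst control, to be matched with the adjacent C11 centre). The step needs regioselectivity for C3 over C4, secured because the alternative would put rhodium on a tertiary benzylic carbon and build a quaternary centre in a 2-indanone, and chemoselectivity over the trisubstituted side-chain alkene, which is hindered and cannot reach the acyl metal in a small ring.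

**Step 6**
Reactants: 9 (4S)-6-({[tert-butyl(dimethyl)silyl]oxy}methyl)-8-methoxy-4-[(2S)-6-methylhept-5-en-2-yl]-3,4-dihydronaphthalen-2(1H)-one
Product: 12 (1S,4S)-6-({[tert-butyl(dimethyl)silyl]oxy}methyl)-8-methoxy-1-methyl-4-[(2S)-6-methylhept-5-en-2-yl]-3,4-dihydronaphthalen-2(1H)-one, via pyrrolidine enamine 10 (not isolated), via iminium iodide 11 (not isolated)
Conditions: pyrrolidine, toluene, reflux (Dean–Stark); MeI, MeCN, 60 °C; aq. AcOH/NaOAc, rt; DBU (cat.), CH2Cl2, rt
Reagents that add atoms: iodomethane, CI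
Why: Stork enamine alkylation, in which the enamine forms toward benzylic C1 (conjugation with ring A), MeI alkylates it once from the face away from the pseudoaxial C4 chain, and the ketone released on hydrolysis is equilibrated through its enol to the 1,4-trans isomer, where the C1 methyl and the C4 chain are both pseudoaxial and so avoid peri strain with the C8 methoxy group and with H5.

**Step 7**
Reactants: 12 (1S,4S)-6-({[tert-butyl(dimethyl)silyl]oxy}methyl)-8-methoxy-1-methyl-4-[(2S)-6-methylhept-5-en-2-yl]-3,4-dihydronaphthalen-2(1H)-one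
Product: 13 (1S,2S,4S)-6-({[tert-butyl(dimethyl)silyl]oxy}methyl)-8-methoxy-1-methyl-4-[(2S)-6-methylhept-5-en-2-yl]-1,2,3,4-tetrahydronaphthalen-2-ol
Conditions: (R)-2-methyl-CBS-oxazaborolidine (20 mol %), catecholborane, toluene, −78 °C; then MeOH, aq. NaOH
Reagents that add atoms: none
Why: Corey–Bakshi–Shibata reduction, in which the (R)-oxazaborolidine binds the ketone with the branched C1 flank as the large group and delivers hydride to the face opposite the pseudoaxial C4 chain, which should give the (2S) carbinol trans to the C1 methyl; catecholborane at −78 °C neither hydroborates the trisubstituted alkene nor epimerises C1.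

**Step 8**
Reactants: 13 (1S,2S,4S)-6-({[tert-butyl(dimethyl)silyl]oxy}methyl)-8-methoxy-1-methyl-4-[(2S)-6-methylhept-5-en-2-yl]-1,2,3,4-tetrahydronaphthalen-2-ol
Product: 14 (1S,2S,4S)-6-(hydroxymethyl)-8-methoxy-1-methyl-4-[(2S)-6-methylhept-5-en-2-yl]-1,2,3,4-tetrahydronaphthalen-2-ol
Conditions: Bu4NF, THF, 0 °C to rt
Reagents that add atoms: none
Why: Fluoride cleaves the silicon–oxygen bond of the benzylic TBS ether.

**Step 9**
Reactants: 14 (1S,2S,4S)-6-(hydroxymethyl)-8-methoxy-1-methyl-4-[(2S)-6-methylhept-5-en-2-yl]-1,2,3,4-tetrahydronaphthalen-2-ol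
Product: 15 (1S,2S,4S)-6-(hydroxymethyl)-1-methyl-4-[(2S)-6-methylhept-5-en-2-yl]-1,2,3,4-tetrahydronaphthalene-2,8-diol
Conditions: NaSEt, DMF, 130 °C; then aq. HCl work-up
Reagents that add atoms: none
Why: Nucleophilic demethylation, in which ethanethiolate attacks the methyl carbon of the aryl methyl ether and releases the phenoxide, under conditions to which the alcohols, the benzylic stereocentres and the isolated alkene are inert.

**Step 10**
Reactants: 15 (1S,2S,4S)-6-(hydroxymethyl)-1-methyl-4-[(2S)-6-methylhept-5-en-2-yl]-1,2,3,4-tetrahydronaphthalene-2,8-diol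
Product: 16 [(1S,2S,4S)-2,8-diacetoxy-1-methyl-4-[(2S)-6-methylhept-5-en-2-yl]-1,2,3,4-tetrahydronaphthalen-6-yl]methyl acetate
Conditions: Ac2O, pyridine, DMAP (cat.), CH2Cl2, rt
Reagents that add atoms: acetic anhydride, CC(=O)OC(C)=O
Why: DMAP-catalysed acylation esterifies the primary, the secondary and the phenolic hydroxyl groups.

**Step 11**
Reactants: 16 [(1S,2S,4S)-2,8-diacetoxy-1-methyl-4-[(2S)-6-methylhept-5-en-2-yl]-1,2,3,4-tetrahydronaphthalen-6-yl]methyl acetate
Product: 17 [(1S,2S,4S)-2-acetoxy-8-hydroxy-1-methyl-4-[(2S)-6-methylhept-5-en-2-yl]-1,2,3,4-tetrahydronaphthalen-6-yl]methyl acetate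
Conditions: NH4OAc, MeOH/H2O (4:1), rt
Reagents that add atoms: none
Why: An aryl acetate is a far better acyl donor than an alkyl acetate, so mild buffered solvolysis should remove the phenolic acetate only and leave the primary and the secondary acetate.

**Compound list**

1 | (3-chloro-5-methoxyphenyl)methanol | COc1cc(Cl)cc(CO)c1 | starting material
2 | tert-butyl[(3-chloro-5-methoxyphenyl)methoxy]dimethylsilane | COc1cc(Cl)cc(CO[Si](C)(C)C(C)(C)C)c1 | intermediate
3 | oxirane | C1CO1 | starting material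
4 | [4-({[tert-butyl(dimethyl)silyl]oxy}methyl)-2-chloro-6-methoxyphenyl]lithium | [Li]c1c(Cl)cc(CO[Si](C)(C)C(C)(C)C)cc1OC | intermediate (not isolated)
5 | 2-[4-({[tert-butyl(dimethyl)silyl]oxy}methyl)-2-chloro-6-methoxyphenyl]ethan-1-ol | OCCc1c(Cl)cc(CO[Si](C)(C)C(C)(C)C)cc1OC | intermediate
6 | (S)-β-citronellene [(3S)-3,7-dimethylocta-1,6-diene] | C=C[C@@H](C)CCC=C(C)C | starting material
7 | tert-butyl({3-[(3S)-3,7-dimethylocta-1,6-dien-2-yl]-5-methoxy-4-{2-[(triethylsilyl)oxy]ethyl}phenyl}methoxy)dimethylsilane | CC[Si](CC)(CC)OCCc1c(C(=C)[C@@H](C)CCC=C(C)C)cc(CO[Si](C)(C)C(C)(C)C)cc1OC | intermediate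
8 | 2-[4-({[tert-butyl(dimethyl)silyl]oxy}methyl)-2-[(3S)-3,7-dimethylocta-1,6-dien-2-yl]-6-methoxyphenyl]acetaldehyde | O=CCc1c(C(=C)[C@@H](C)CCC=C(C)C)cc(CO[Si](C)(C)C(C)(C)C)cc1OC | intermediate
9 | (4S)-6-({[tert-butyl(dimethyl)silyl]oxy}methyl)-8-methoxy-4-[(2S)-6-methylhept-5-en-2-yl]-3,4-dihydronaphthalen-2(1H)-one | CC(C)(C)[Si](C)(C)OCc1cc(OC)c2c(c1)[C@H]([C@@H](C)CCC=C(C)C)CC(=O)C2 | intermediate
10 | 1-[(4S)-6-({[tert-butyl(dimethyl)silyl]oxy}methyl)-8-methoxy-4-[(2S)-6-methylhept-5-en-2-yl]-3,4-dihydronaphthalen-2-yl]pyrrolidine | CC(C)(C)[Si](C)(C)OCc1cc(OC)c2c(c1)[C@H]([C@@H](C)CCC=C(C)C)CC(N3CCCC3)=C2 | intermediate (not isolated)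
11 | 1-[(4S)-6-({[tert-butyl(dimethyl)silyl]oxy}methyl)-8-methoxy-1-methyl-4-[(2S)-6-methylhept-5-en-2-yl]-3,4-dihydronaphthalen-2(1H)-ylidene]pyrrolidin-1-ium iodide (C1 epimers) | CC(C)(C)[Si](C)(C)OCc1cc(OC)c2c(c1)[C@H]([C@@H](C)CCC=C(C)C)CC(=[N+]3CCCC3)C2C.[I-] | intermediate (not isolated)
12 | (1S,4S)-6-({[tert-butyl(dimethyl)silyl]oxy}methyl)-8-methoxy-1-methyl-4-[(2S)-6-methylhept-5-en-2-yl]-3,4-dihydronaphthalen-2(1H)-one | CC(C)(C)[Si](C)(C)OCc1cc(OC)c2c(c1)[C@H]([C@@H](C)CCC=C(C)C)CC(=O)[C@H]2C | intermediate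
13 | (1S,2S,4S)-6-({[tert-butyl(dimethyl)silyl]oxy}methyl)-8-methoxy-1-methyl-4-[(2S)-6-methylhept-5-en-2-yl]-1,2,3,4-tetrahydronaphthalen-2-ol | CC(C)(C)[Si](C)(C)OCc1cc(OC)c2c(c1)[C@H]([C@@H](C)CCC=C(C)C)C[C@H](O)[C@H]2C | intermediate
14 | (1S,2S,4S)-6-(hydroxymethyl)-8-methoxy-1-methyl-4-[(2S)-6-methylhept-5-en-2-yl]-1,2,3,4-tetrahydronaphthalen-2-ol | OCc1cc(OC)c2c(c1)[C@H]([C@@H](C)CCC=C(C)C)C[C@H](O)[C@H]2C | intermediate
15 | (1S,2S,4S)-6-(hydroxymethyl)-1-methyl-4-[(2S)-6-methylhept-5-en-2-yl]-1,2,3,4-tetrahydronaphthalene-2,8-diol | OCc1cc(O)c2c(c1)[C@H]([C@@H](C)CCC=C(C)C)C[C@H](O)[C@H]2C | intermediate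
16 | [(1S,2S,4S)-2,8-diacetoxy-1-methyl-4-[(2S)-6-methylhept-5-en-2-yl]-1,2,3,4-tetrahydronaphthalen-6-yl]methyl acetate | CC(=O)OCc1cc(OC(C)=O)c2c(c1)[C@H]([C@@H](C)CCC=C(C)C)C[C@H](OC(C)=O)[C@H]2C | intermediate
17 | [(1S,2S,4S)-2-acetoxy-8-hydroxy-1-methyl-4-[(2S)-6-methylhept-5-en-2-yl]-1,2,3,4-tetrahydronaphthalen-6-yl]methyl acetate | CC(=O)OCc1cc(O)c2c(c1)[C@H]([C@@H](C)CCC=C(C)C)C[C@H](OC(C)=O)[C@H]2C | target

**Count**

Total steps: 11. Longest linear sequence: 11 steps (1 to 17).

**Steps most likely to fail**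

1. Step 5 (proposed new method). What may go wrong: decarbonylation of the acyl rhodium hydride, chain-walking of the alkene into conjugation with loss of the C11 centre, or poor facial selectivity in the hydride insertion. The fallback uses known chemistry, sets out from 7 and comes back at 9.
   - Enantioselective protoboration of the 1,1-disubstituted styrene with B2pin2 and MeOH under a chiral N-heterocyclic carbene complex of CuCl (monovalent copper) with NaOt-Bu should set C4 by catalyst control and give the primary pinacol boronate F1.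
   - NaBO3·4H2O oxidation would give the primary alcohol F2.
   - I2, PPh3 and imidazole at 0 °C would give the primary iodide F3.
   - Swern oxidation of the triethylsilyl ether would give the iodo aldehyde F4.
   - A samarium Barbier cyclisation (SmI2, HMPA, THF, −78 °C) would form the C2–C3 bond and give the 2-tetralol F5 as a mixture of C2 epimers.
   - Dess–Martin oxidation would converge both epimers on ketone 9.

2. Step 6. What may go wrong: an unfavourable trans/cis equilibrium at C1, incomplete equilibration, or over-methylation. The fallback replaces thermodynamic control by auxiliary control, sets out from 9 and comes back at 12.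
   - Condensation with 1-amino-2-(methoxymethyl)pyrrolidine (RAMP or SAMP), in the antipode that leads to the (1S) centre of 12, would give the hydrazone F6.
   - Deprotonation with LiN(i-Pr)2 at benzylic C1 and alkylation of the azaenolate with MeI at −100 °C would give the C1-methylated hydrazone F7, with the methyl face set by the auxiliary.
   - Two-phase cleavage with aqueous oxalic acid would release 12 as a single C1 epimer, to be reduced at once in step 7.

3. Step 7. What may go wrong: substrate (Felkin-type) control overriding the catalyst, so that hydride arrives anti to the C1 methyl and the C2 epimer forms. The fallback exploits that bias and then inverts C2; it sets out from 12 and comes back at 13.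
   - LiBH(s-Bu)3 in THF at −78 °C should give the (2R) alcohol F8.
   - Mitsunobu inversion with 4-nitrobenzoic acid, PPh3 and diisopropyl azodicarboxylate would give the inverted 4-nitrobenzoate F9. Elimination toward the styrene-type alkene is the competing process to watch here.
   - Methanolysis with K2CO3 in MeOH would give 13.

**Further compounds**

F1 | step 5 | tert-butyl({3-[(2S,3S)-3,7-dimethyl-1-(4,4,5,5-tetramethyl-1,3,2-dioxaborolan-2-yl)oct-6-en-2-yl]-5-methoxy-4-{2-[(triethylsilyl)oxy]ethyl}phenyl}methoxy)dimethylsilane | CC[Si](CC)(CC)OCCc1c([C@@H](CB2OC(C)(C)C(C)(C)O2)[C@@H](C)CCC=C(C)C)cc(CO[Si](C)(C)C(C)(C)C)cc1OC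
F2 | step 5 | (2S,3S)-2-[5-({[tert-butyl(dimethyl)silyl]oxy}methyl)-3-methoxy-2-{2-[(triethylsilyl)oxy]ethyl}phenyl]-3,7-dimethyloct-6-en-1-ol | CC[Si](CC)(CC)OCCc1c([C@@H](CO)[C@@H](C)CCC=C(C)C)cc(CO[Si](C)(C)C(C)(C)C)cc1OC
F3 | step 5 | tert-butyl({3-[(2S,3S)-1-iodo-3,7-dimethyloct-6-en-2-yl]-5-methoxy-4-{2-[(triethylsilyl)oxy]ethyl}phenyl}methoxy)dimethylsilane | CC[Si](CC)(CC)OCCc1c([C@@H](CI)[C@@H](C)CCC=C(C)C)cc(CO[Si](C)(C)C(C)(C)C)cc1OC
F4 | step 5 | 2-[4-({[tert-butyl(dimethyl)silyl]oxy}methyl)-2-[(2S,3S)-1-iodo-3,7-dimethyloct-6-en-2-yl]-6-methoxyphenyl]acetaldehyde | O=CCc1c([C@@H](CI)[C@@H](C)CCC=C(C)C)cc(CO[Si](C)(C)C(C)(C)C)cc1OC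
F5 | step 5 | (4S)-6-({[tert-butyl(dimethyl)silyl]oxy}methyl)-8-methoxy-4-[(2S)-6-methylhept-5-en-2-yl]-1,2,3,4-tetrahydronaphthalen-2-ol (C2 epimers) | CC(C)(C)[Si](C)(C)OCc1cc(OC)c2c(c1)[C@H]([C@@H](C)CCC=C(C)C)CC(O)C2
F6 | step 6 | RAMP or SAMP hydrazone of ketone 9, N-[2-(methoxymethyl)pyrrolidin-1-yl]imine at C2 (auxiliary stereochemistry not shown here or in F7) | CC(C)(C)[Si](C)(C)OCc1cc(OC)c2c(c1)[C@H]([C@@H](C)CCC=C(C)C)CC(=NN3CCCC3COC)C2
F7 | step 6 | RAMP or SAMP hydrazone of ketone 12, C1 methyl trans to the C4 chain | CC(C)(C)[Si](C)(C)OCc1cc(OC)c2c(c1)[C@H]([C@@H](C)CCC=C(C)C)CC(=NN3CCCC3COC)[C@H]2C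
F8 | step 7 | (1S,2R,4S)-6-({[tert-butyl(dimethyl)silyl]oxy}methyl)-8-methoxy-1-methyl-4-[(2S)-6-methylhept-5-en-2-yl]-1,2,3,4-tetrahydronaphthalen-2-ol | CC(C)(C)[Si](C)(C)OCc1cc(OC)c2c(c1)[C@H]([C@@H](C)CCC=C(C)C)C[C@@H](O)[C@H]2C
F9 | step 7 | (1S,2S,4S)-6-({[tert-butyl(dimethyl)silyl]oxy}methyl)-8-methoxy-1-methyl-4-[(2S)-6-methylhept-5-en-2-yl]-1,2,3,4-tetrahydronaphthalen-2-yl 4-nitrobenzoate | CC(C)(C)[Si](C)(C)OCc1cc(OC)c2c(c1)[C@H]([C@@H](C)CCC=C(C)C)C[C@H](OC(=O)c3ccc(cc3)[N+](=O)[O-])[C@H]2C
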